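Ring A of the dihydroisoquinoline (C4a, C5, C6, C7, C8, C8a) carries oxygen at C6 and C8, the C1 acetyl-derived carbon on C8a and the C4 chain on C4a. This is the alternating pattern of a folded C1/C8/C6/C4a tetraketone, so the route rests on cutting C4a–C8a. In one operation, hydroxide unmasks a 4-pyranone to that tetraketone and an intramolecular aldol condensation aromatises it. This gives the acetylresorcinol with the C5–C1' biaryl bond and the (S)-carbamate chain already in place. The precursor is a 6-methyl-4-pyranone whose C2 substituent is a methine carrying the 4,5-dimethoxy-2-methylnaphth-1-yl group and the (S)-3-(Boc-amino)butanoyl group.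

Key step: step 9

Assumption: the SMILES fixes only C3 (S) and does not encode the hindered C5–C1' axis, so both atropo-diastereomers correspond to it; the route does not control the axis, and the two forms would be separated by chromatography at 28 if a single one is wanted.

Numbering: isoquinoline numbers are used for the polyketide carbons and primed numbers for the naphthalene. In the pyranone, ring C6 = C1, C5 = C8a, C4 = C8, C3 = C7 and C2 = C6. The exocyclic methine is C5, the side-chain ketone is C4a, and the chain continues with C4 and C3.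

Step 1
Reactants: 1 2-bromoanisole; 2 hexacarbonylchromium Cr(CO)6
Product: 5 pentacarbonyl[methoxy(2-methoxyphenyl)carbene]chromium, via 2-methoxyphenyllithium 3 (not isolated), via lithium acylchromate 4 (not isolated)
Conditions: n-BuLi, Et2O, −78 to 0 °C; Cr(CO)6, Et2O, 0 °C to rt; Me3OBF4, CH2Cl2, 0 °C to rt
Reagents that add atoms: trimethyloxonium tetrafluoroborate, C[O+](C)C.F[B-](F)(F)F
Why: Bromine–lithium exchange gives aryllithium 3, which adds to a carbonyl ligand of Cr(CO)6 to give acylchromate 4, and O-methylation with the hard oxonium salt completes a standard Fischer carbene synthesis.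

Step 2
Reactants: 5 pentacarbonyl[methoxy(2-methoxyphenyl)carbene]chromium; 6 propyne
Product: 8 4,5-dimethoxy-2-methylnaphthalen-1-ol, via Cr(CO)3 naphthol complex 7 (not isolated)
Conditions: propyne (excess), THF, 50 °C, sealed tube; then air, Et2O, rt, short silica filtration, used at once
Reagents that add atoms: none
Why: In this Dötz benzannulation the unsubstituted alkyne carbon bonds to the carbene carbon and the methyl-bearing carbon to the inserted CO (the usual regiochemistry of terminal alkynes), ring closure onto the free ortho position of the anisyl ring places OH at C1', methyl at C2' and methoxy at C4' and C5', and brief aeration strips Cr(CO)3.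

Step 3
Reactants: 8 4,5-dimethoxy-2-methylnaphthalen-1-ol
Product: 9 4,5-dimethoxy-2-methylnaphthalen-1-yl trifluoromethanesulfonate
Conditions: Tf2O, pyridine, CH2Cl2, −10 to 0 °C
Reagents that add atoms: trifluoromethanesulfonic anhydride, O=S(=O)(OS(=O)(=O)C(F)(F)F)C(F)(F)F
Why: O-Sulfonylation of the naphthol turns the CO-derived oxygen into a cross-coupling leaving group and at the same time removes the oxidation-prone hydroquinone monoether function.

Step 4
Reactants: 9 4,5-dimethoxy-2-methylnaphthalen-1-yl trifluoromethanesulfonate; 10 methyl bromoacetate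
Product: 12 methyl 2-(4,5-dimethoxy-2-methylnaphthalen-1-yl)acetate, via Reformatsky reagent 11 (not isolated)
Conditions: 10, Zn dust (Me3SiCl-activated), THF, 40 °C; then 9, Pd2(dba)3 (cat), XPhos (cat), THF, 65 °C
Reagents that add atoms: none
Why: In this Negishi-type coupling of a Reformatsky reagent (palladium-catalysed α-arylation of a zinc ester enolate), the bulky electron-rich biarylphosphine lets zerovalent palladium insert into the hindered C1'–OTf bond and the small, weakly basic zinc enolate delivers the CH2CO2Me unit without attacking the ester.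

Step 5
Reactants: 12 methyl 2-(4,5-dimethoxy-2-methylnaphthalen-1-yl)acetate; 13 acetylacetone
Product: 15 1-(4,5-dimethoxy-2-methylnaphthalen-1-yl)heptane-2,4,6-trione, via dilithioacetylacetone 14 (not isolated)
Conditions: 13 (3 equiv), LiN(iPr)2 (6 equiv), THF, −78 to 0 °C; then 12, 0 °C to rt; cold 1 M HCl to pH 4
Reagents that add atoms: none
Why: This is a Claisen-type acylation of the acetylacetone 1,3-dianion, which reacts only at its more basic terminal carbon, while the excess dianion takes up the acidic protons of the triketone as it forms and the cold acidic quench avoids base-induced cyclisation.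

Step 6
Reactants: 15 1-(4,5-dimethoxy-2-methylnaphthalen-1-yl)heptane-2,4,6-trione
Product: 16 2-[(4,5-dimethoxy-2-methylnaphthalen-1-yl)methyl]-6-methyl-4H-pyran-4-one
Conditions: TsOH·H2O (cat), toluene, reflux, Dean–Stark
Reagents that add atoms: none
Why: Acid-catalysed cyclodehydration of a 1,3,5-triketone (the enol oxygen of one outer carbonyl adds to the other outer carbonyl and water is lost) is the standard entry to 2,6-disubstituted 4-pyranones, and a catalytic sulfonic acid is chosen to spare the electron-rich naphthalene.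

Step 7
Reactants: 17 (S)-3-(tert-butoxycarbonylamino)butanoic acid
Product: 19 tert-butyl N-[(2S)-4-[methoxy(methyl)amino]-4-oxobutan-2-yl]carbamate, via acyl imidazolide 18 (not isolated)
Conditions: 1,1'-carbonyldiimidazole, CH2Cl2, rt; then MeNH(OMe)·HCl, rt
Reagents that add atoms: N,O-dimethylhydroxylamine hydrochloride, CNOC.Cl
Why: Carbonyldiimidazole activation followed by aminolysis (Weinreb amide formation) does not touch the stereocentre, which is β to the carbonyl group, so the S configuration of the later C3 is taken unchanged from the chiral pool.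

Step 8
Reactants: 16 2-[(4,5-dimethoxy-2-methylnaphthalen-1-yl)methyl]-6-methyl-4H-pyran-4-one; 19 tert-butyl N-[(2S)-4-[methoxy(methyl)amino]-4-oxobutan-2-yl]carbamate
Product: 22 tert-butyl N-[(2S)-5-(4,5-dimethoxy-2-methylnaphthalen-1-yl)-5-(6-methyl-4-oxo-4H-pyran-2-yl)-4-oxopentan-2-yl]carbamate (both C5 epimers), via lithium dienolate 20 (not isolated), via N-lithio amide 21 (not isolated)
Conditions: 16, LiN(SiMe3)2 (1.05 equiv), THF, −78 to −20 °C, then −78 °C; add 21 [from 19, LiN(SiMe3)2 (1.0 equiv), THF, −78 °C]; −78 to −20 °C; AcOH quench at −78 °C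
Reagents that add atoms: none
Why: This is a lateral (vinylogous) deprotonation of a 2-alkyl-4-pyranone followed by Claisen-type C-acylation with a Weinreb amide, in which equilibration through HN(SiMe3)2 funnels the anion to the more acidic aryl-bearing methylene rather than the 6-methyl group, prior N-lithiation of the carbamate blocks proton transfer and E1cB loss of nitrogen, and the uncontrolled C5 centre is of no consequence because it becomes sp2 in step 9.

Step 9
Reactants: 22 tert-butyl N-[(2S)-5-(4,5-dimethoxy-2-methylnaphthalen-1-yl)-5-(6-methyl-4-oxo-4H-pyran-2-yl)-4-oxopentan-2-yl]carbamate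
Product: 25 tert-butyl N-[(2S)-1-[2-acetyl-3,5-dihydroxy-6-(4,5-dimethoxy-2-methylnaphthalen-1-yl)phenyl]propan-2-yl]carbamate, via tetraketone 23 (not isolated), via aldol adduct 24 (not isolated)
Conditions: 1 M aq KOH (6 equiv), 1,4-dioxane, argon, rt to 45 °C; then 1 M HCl, 0 °C, to pH 5
Reagents that add atoms: water (delivered as hydroxide from KOH), O
Why: Hydroxide first removes the very acidic C5–H and then adds in conjugate fashion to an oxygen-bearing ring carbon of the pyranone, most plausibly the unhindered methyl-bearing one that becomes C1 (addition at the carbon that becomes C6 leads to the same species), and ring opening releases tetraketone 23 as its polyenolate. The C8a carbon, flanked by the C1 and C8 carbonyl groups, then attacks the C4a ketone to give aldol 24, a 6-(enolendo)-exo-trig closure when written from the C8 enolate, and loss of water followed by enolisation of the C6 and C8 carbonyl groups makes ring A aromatic and the sequence irreversible. The closest known reaction type is the base-induced conversion of 2-(2-oxoalkyl)-4-pyranones into acylresorcinols, the laboratory counterpart of polyketide folding. No stereocentre is created: C5 becomes sp2 so both epimers of 22 converge, C3 lies outside every enolisable position and stays S, and the C5–C1' axis that becomes configurationally stable here is not controlled. The selectivity needed is the choice of folding, and the substrate secures it because C8a is the only doubly activated carbon whose six-membered aldol can aromatise: attack of C5 on the C1 carbonyl would make C5 quaternary and reverts, while C4 and the terminal methyl group are singly activated and far less acidic. The same C5 enolate lowers the acidity of C4 and shields the C4a–C5 bond, which should hold back E1cB loss of the carbamate and retro-Claisen cleavage as long as the base is dilute, alcohol-free and only gently warmed.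

Step 10
Reactants: 25 tert-butyl N-[(2S)-1-[2-acetyl-3,5-dihydroxy-6-(4,5-dimethoxy-2-methylnaphthalen-1-yl)phenyl]propan-2-yl]carbamate
Product: 26 tert-butyl N-[(2S)-1-[2-acetyl-3,5-dimethoxy-6-(4,5-dimethoxy-2-methylnaphthalen-1-yl)phenyl]propan-2-yl]carbamate
Conditions: Me2SO4 (excess), K2CO3, acetone, reflux
Reagents that add atoms: dimethyl sulfate, COS(=O)(=O)OC
Why: In this Williamson-type O-methylation of both phenols the hard electrophile favours oxygen over the C7 carbon, reflux with excess reagent overcomes the hydrogen bond between the C8 hydroxyl and the acetyl group, and K2CO3 does not ionise the carbamate N–H.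

Step 11
Reactants: 26 tert-butyl N-[(2S)-1-[2-acetyl-3,5-dimethoxy-6-(4,5-dimethoxy-2-methylnaphthalen-1-yl)phenyl]propan-2-yl]carbamate
Product: 28 O-methylancistrocladinine [(3S)-5-(4,5-dimethoxy-2-methylnaphthalen-1-yl)-6,8-dimethoxy-1,3-dimethyl-3,4-dihydroisoquinoline], via amino ketone hydrochloride 27 (not isolated)
Conditions: 4 M HCl in 1,4-dioxane, 0 °C to rt; concentrate; 1 M aq NaOH, CH2Cl2, rt
Reagents that add atoms: none
Why: Acidolysis of the Boc group gives ammonium salt 27 and, once the amine is liberated, intramolecular amine–ketone condensation (6-exo-trig addition to the acetyl carbonyl, then dehydration) closes the C1=N ring of the 3,4-dihydroisoquinoline without involving C3, which keeps its S configuration.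

Compound list
1 | 2-bromoanisole | COc1ccccc1Br | starting material
2 | hexacarbonylchromium Cr(CO)6 | [Cr].[C-]#[O+].[C-]#[O+].[C-]#[O+].[C-]#[O+].[C-]#[O+].[C-]#[O+] | starting material
3 | 2-methoxyphenyllithium | [Li]c1ccccc1OC | intermediate
4 | lithium pentacarbonyl[(2-methoxyphenyl)(oxido)carbene]chromate | [Li+].COc1ccccc1C([O-])=[Cr].[C-]#[O+].[C-]#[O+].[C-]#[O+].[C-]#[O+].[C-]#[O+] | intermediate
5 | pentacarbonyl[methoxy(2-methoxyphenyl)carbene]chromium | COC(=[Cr])c1ccccc1OC.[C-]#[O+].[C-]#[O+].[C-]#[O+].[C-]#[O+].[C-]#[O+] | intermediate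
6 | propyne | CC#C | starting material
7 | tricarbonyl(4,5-dimethoxy-2-methylnaphthalen-1-ol)chromium | Cc1cc(OC)c2c(OC)cccc2c1O.[Cr].[C-]#[O+].[C-]#[O+].[C-]#[O+] | intermediate
8 | 4,5-dimethoxy-2-methylnaphthalen-1-ol | Cc1cc(OC)c2c(OC)cccc2c1O | intermediate
9 | 4,5-dimethoxy-2-methylnaphthalen-1-yl trifluoromethanesulfonate | Cc1cc(OC)c2c(OC)cccc2c1OS(=O)(=O)C(F)(F)F | intermediate
10 | methyl bromoacetate | COC(=O)CBr | starting material
11 | bromo(2-methoxy-2-oxoethyl)zinc | COC(=O)C[Zn]Br | intermediate
12 | methyl 2-(4,5-dimethoxy-2-methylnaphthalen-1-yl)acetate | COC(=O)Cc1c(C)cc(OC)c2c(OC)cccc12 | intermediate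
13 | acetylacetone | CC(=O)CC(C)=O | starting material
14 | dilithioacetylacetone (bis-enolate) | [Li+].[Li+].C=C([O-])C=C(C)[O-] | intermediate
15 | 1-(4,5-dimethoxy-2-methylnaphthalen-1-yl)heptane-2,4,6-trione | CC(=O)CC(=O)CC(=O)Cc1c(C)cc(OC)c2c(OC)cccc12 | intermediate
16 | 2-[(4,5-dimethoxy-2-methylnaphthalen-1-yl)methyl]-6-methyl-4H-pyran-4-one | CC1=CC(=O)C=C(O1)Cc1c(C)cc(OC)c2c(OC)cccc12 | intermediate
17 | (S)-3-(tert-butoxycarbonylamino)butanoic acid | C[C@@H](CC(=O)O)NC(=O)OC(C)(C)C | starting material
18 | tert-butyl N-[(2S)-4-(imidazol-1-yl)-4-oxobutan-2-yl]carbamate | C[C@@H](CC(=O)n1ccnc1)NC(=O)OC(C)(C)C | intermediate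
19 | tert-butyl N-[(2S)-4-[methoxy(methyl)amino]-4-oxobutan-2-yl]carbamate | C[C@@H](CC(=O)N(C)OC)NC(=O)OC(C)(C)C | intermediate
20 | lithium 2-[(4,5-dimethoxy-2-methylnaphthalen-1-yl)methylidene]-6-methyl-2H-pyran-4-olate | [Li+].CC1=CC([O-])=CC(=Cc2c(C)cc(OC)c3c(OC)cccc23)O1 | intermediate
21 | N-lithio derivative of 19 | [Li+].C[C@@H](CC(=O)N(C)OC)[N-]C(=O)OC(C)(C)C | intermediate
22 | tert-butyl N-[(2S)-5-(4,5-dimethoxy-2-methylnaphthalen-1-yl)-5-(6-methyl-4-oxo-4H-pyran-2-yl)-4-oxopentan-2-yl]carbamate (both C5 epimers) | CC1=CC(=O)C=C(O1)C(c1c(C)cc(OC)c2c(OC)cccc12)C(=O)C[C@H](C)NC(=O)OC(C)(C)C | intermediate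
23 | tert-butyl N-[(2S)-5-(4,5-dimethoxy-2-methylnaphthalen-1-yl)-4,6,8,10-tetraoxoundecan-2-yl]carbamate | CC(=O)CC(=O)CC(=O)C(c1c(C)cc(OC)c2c(OC)cccc12)C(=O)C[C@H](C)NC(=O)OC(C)(C)C | intermediate
24 | tert-butyl N-[(2S)-1-[2-acetyl-6-(4,5-dimethoxy-2-methylnaphthalen-1-yl)-1-hydroxy-3,5-dioxocyclohexyl]propan-2-yl]carbamate (ring centres undefined) | CC(=O)C1C(=O)CC(=O)C(c2c(C)cc(OC)c3c(OC)cccc23)C1(O)C[C@H](C)NC(=O)OC(C)(C)C | intermediate
25 | tert-butyl N-[(2S)-1-[2-acetyl-3,5-dihydroxy-6-(4,5-dimethoxy-2-methylnaphthalen-1-yl)phenyl]propan-2-yl]carbamate | CC(=O)c1c(O)cc(O)c(-c2c(C)cc(OC)c3c(OC)cccc23)c1C[C@H](C)NC(=O)OC(C)(C)C | intermediate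
26 | tert-butyl N-[(2S)-1-[2-acetyl-3,5-dimethoxy-6-(4,5-dimethoxy-2-methylnaphthalen-1-yl)phenyl]propan-2-yl]carbamate | CC(=O)c1c(OC)cc(OC)c(-c2c(C)cc(OC)c3c(OC)cccc23)c1C[C@H](C)NC(=O)OC(C)(C)C | intermediate
27 | 1-[2-[(2S)-2-aminopropyl]-3-(4,5-dimethoxy-2-methylnaphthalen-1-yl)-4,6-dimethoxyphenyl]ethanone hydrochloride | CC(=O)c1c(OC)cc(OC)c(-c2c(C)cc(OC)c3c(OC)cccc23)c1C[C@H](C)N.Cl | intermediate
28 | O-methylancistrocladinine | COc1cc(OC)c(-c2c(C)cc(OC)c3c(OC)cccc23)c2c1C(C)=N[C@@H](C)C2 | target

Total step count: 11. Longest linear sequence: 10 steps (steps 1 to 6 and 8 to 11, from 2-bromoanisole).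

Steps most likely to fail

Step 9. Opening of the anionic pyranone may be sluggish. The aldol also has to pass through the small fraction in which C5 is protonated and the crowded C4a ketone is electrophilic. Forcing the reaction could then bring on retro-Claisen loss of the aminobutanoyl chain, E1cB loss of the carbamate, or folding through the terminal methyl group.

The fallback runs the same aromatisation in the aryl-free, unhindered series and makes the C5–C1' bond afterwards by cross-coupling. It sets out from 19 and 9 and returns at 26.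
- Commercial 2,6-dimethyl-4-pyranone has only one kind of methyl group. It would be deprotonated with LiN(SiMe3)2 and acylated with N-lithiated 19 to give tert-butyl N-[(2S)-5-(6-methyl-4-oxo-4H-pyran-2-yl)-4-oxopentan-2-yl]carbamate F1.
- Aqueous KOH would fold F1 into tert-butyl N-[(2S)-1-(2-acetyl-3,5-dihydroxyphenyl)propan-2-yl]carbamate F2.
- Me2SO4 and K2CO3 would give tert-butyl N-[(2S)-1-(2-acetyl-3,5-dimethoxyphenyl)propan-2-yl]carbamate F3.
- N-bromosuccinimide in MeCN at 0 °C should brominate C5, which is para to the C8 methoxy group, whereas C7 is flanked by two methoxy groups. The product is tert-butyl N-[(2S)-1-(2-acetyl-6-bromo-3,5-dimethoxyphenyl)propan-2-yl]carbamate F4.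
- Miyaura borylation of 9 (B2pin2, PdCl2(dppf), KOAc, dioxane) would give 2-(4,5-dimethoxy-2-methylnaphthalen-1-yl)-4,4,5,5-tetramethyl-1,3,2-dioxaborolane F5.
- Suzuki–Miyaura coupling of F4 with F5 (Pd(OAc)2, SPhos, K3PO4, toluene–water) leads to 26.

Step 8. Two processes may spoil the acylation:
- Metalation or acylation at the 6-methyl group may compete with the hindered benzylic position.
- Addition of the delocalised dienolate to the amide may be slow enough for proton transfer to take over.

The fallback replaces the acylation by aldol addition and oxidation. It sets out from 19 and 16 (as dienolate 20) and returns at 22. Reduction of 19 with LiAlH4 (THF, 0 °C) would give (S)-3-(tert-butoxycarbonylamino)butanal F6. This far more reactive and smaller electrophile would be added to equilibrated 20 at −78 °C to give tert-butyl N-[(2S)-5-(4,5-dimethoxy-2-methylnaphthalen-1-yl)-4-hydroxy-5-(6-methyl-4-oxo-4H-pyran-2-yl)pentan-2-yl]carbamate F7 as a mixture of diastereomers. Oxidation with Dess–Martin periodinane would then give 22.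

Step 5. Proton transfer from the arylacetate methylene to the strongly basic dianion may outrun acylation, which would return the ester on work-up and cap conversion.

The fallback again exchanges acylation for aldol addition and oxidation. It sets out from 12 and returns at 15. Reduction with iBu2AlH (toluene, −78 °C) would give 2-(4,5-dimethoxy-2-methylnaphthalen-1-yl)acetaldehyde F8. Addition of dianion 14 at −78 °C, where carbonyl addition is faster than enolisation, would give 7-(4,5-dimethoxy-2-methylnaphthalen-1-yl)-6-hydroxyheptane-2,4-dione F9. Oxidation with Dess–Martin periodinane would give 15.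

Further compounds
F1 | step 9 | tert-butyl N-[(2S)-5-(6-methyl-4-oxo-4H-pyran-2-yl)-4-oxopentan-2-yl]carbamate | CC1=CC(=O)C=C(O1)CC(=O)C[C@H](C)NC(=O)OC(C)(C)C
F2 | step 9 | tert-butyl N-[(2S)-1-(2-acetyl-3,5-dihydroxyphenyl)propan-2-yl]carbamate | CC(=O)c1c(O)cc(O)cc1C[C@H](C)NC(=O)OC(C)(C)C
F3 | step 9 | tert-butyl N-[(2S)-1-(2-acetyl-3,5-dimethoxyphenyl)propan-2-yl]carbamate | CC(=O)c1c(OC)cc(OC)cc1C[C@H](C)NC(=O)OC(C)(C)C
F4 | step 9 | tert-butyl N-[(2S)-1-(2-acetyl-6-bromo-3,5-dimethoxyphenyl)propan-2-yl]carbamate | CC(=O)c1c(OC)cc(OC)c(Br)c1C[C@H](C)NC(=O)OC(C)(C)C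
F5 | step 9 | 2-(4,5-dimethoxy-2-methylnaphthalen-1-yl)-4,4,5,5-tetramethyl-1,3,2-dioxaborolane | Cc1cc(OC)c2c(OC)cccc2c1B1OC(C)(C)C(C)(C)O1
F6 | step 8 | (S)-3-(tert-butoxycarbonylamino)butanal | C[C@@H](CC=O)NC(=O)OC(C)(C)C
F7 | step 8 | tert-butyl N-[(2S)-5-(4,5-dimethoxy-2-methylnaphthalen-1-yl)-4-hydroxy-5-(6-methyl-4-oxo-4H-pyran-2-yl)pentan-2-yl]carbamate | CC1=CC(=O)C=C(O1)C(c1c(C)cc(OC)c2c(OC)cccc12)C(O)C[C@H](C)NC(=O)OC(C)(C)C
F8 | step 5 | 2-(4,5-dimethoxy-2-methylnaphthalen-1-yl)acetaldehyde | O=CCc1c(C)cc(OC)c2c(OC)cccc12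
F9 | step 5 | 7-(4,5-dimethoxy-2-methylnaphthalen-1-yl)-6-hydroxyheptane-2,4-dione | CC(=O)CC(=O)CC(O)Cc1c(C)cc(OC)c2c(OC)cccc12
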